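**Strategy**

The route reads the core as the singlet-oxygen adduct of a benzene 1,2-oxide. In the cyclohexene ring the C3 and C6 hydroxyls are cis across C4=C5 and both trans to the C1–C2 oxirane. One photooxygenation adds O2 across C3/C6 of the diene C3=C4–C5=C6, forms both C–O bonds and fixes C1 and C2, which until then invert through the oxepin. The substrate is the 1,4-disubstituted benzene oxide 12, carrying CH2OTBS at C4 and an (S)-1-hydroxybut-2-ynyl group at C1 whose hydroxyl is left free to steer the oxygen by hydrogen bonding. The propyne later becomes a Z-iodide for Suzuki union with a geranyl-acetate-derived alkenylboronate.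

Key step: step 8

**Remarks on the chemistry**

- Numbering: core C1 (oxirane carbon bearing the side chain), C2 (oxirane CH), C3, C4 (bears CH2O), C5, C6; side chain C1' (carbinol), C2', C3' (bears CH3), C4', C5'. With C1→C6 drawn clockwise, the oxirane oxygen points to the viewer and C1', 3-O and 6-O point away.
- Assumption: the absolute configuration is the one encoded in the target SMILES, and geranyl acetate is taken as a purchasable material.
- The ring stereocentres made in steps 4–6 are erased in step 7. Compounds 10 and 11 are carried as ring-diastereomer mixtures and their SMILES define only C1'.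
- The carbinol is (R) by CIP at the cyclohexenyl stage (10) and (S) from 11 onward, with no change in space, because C1 then carries oxygen.
- The C1' hydroxyl of 12 is deliberately unprotected. In the invertomer with the target ring configuration the C1' oxygen lies beside C6 on the attack face. A bulky ether there would penalise that invertomer, whereas a free hydroxyl can assist the attack.

**Route**

Step 1
Reactants: 1 2-methyl-2-vinyloxirane
Product: 3 tert-butyl(dimethyl)[(2-methylidenebut-3-en-1-yl)oxy]silane, via lithium 2-methylidenebut-3-en-1-olate 2 (not isolated)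
Conditions: LDA, Et2O, 0 °C → rt; then TBSCl, DMAP (cat.), THF, rt
Reagents that add atoms: tert-butyldimethylsilyl chloride, CC(C)(C)[Si](C)(C)Cl
Why: Base-induced isomerisation of the vinyl oxirane to the allylic alkoxide (β-elimination, the amide removing a methyl proton) gives the dienyl alkoxide, which is silylated in the same flask so the volatile dienol is never isolated.

Step 2
Reactants: 3 tert-butyl(dimethyl)[(2-methylidenebut-3-en-1-yl)oxy]silane; 4 ethyl propiolate
Product: 5 ethyl 4-({[tert-butyl(dimethyl)silyl]oxy}methyl)cyclohexa-1,4-diene-1-carboxylate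
Conditions: EtAlCl2 (20 mol %), CH2Cl2, −40 → 0 °C
Reagents that add atoms: none
Why: Lewis-acid-catalysed Diels–Alder reaction of a 2-substituted butadiene with a propiolate follows the "para" rule (the diene CH2 next to the substituted carbon bonds to the propiolate β-carbon), giving the 1,4-disubstituted cyclohexa-1,4-diene.

Step 3
Reactants: 5 ethyl 4-({[tert-butyl(dimethyl)silyl]oxy}methyl)cyclohexa-1,4-diene-1-carboxylate; 6 prop-1-yn-1-ylmagnesium bromide
Product: 8 1-[4-({[tert-butyl(dimethyl)silyl]oxy}methyl)cyclohexa-1,4-dien-1-yl]but-2-yn-1-one, via Weinreb amide 7 (not isolated)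
Conditions: MeNH(OMe)·HCl, i-PrMgCl, THF, −20 °C; then 6, 0 °C; inverse quench into cold 1 M HCl
Reagents that add atoms: none
Why: Weinreb ketone synthesis in one flask: the magnesium amide converts the ester into the N-methoxy-N-methylamide, whose chelated adduct with the alkynyl Grignard reagent releases the ynone only on acidic quench, so over-addition and amine conjugate addition are avoided.

Step 4
Reactants: 8 1-[4-({[tert-butyl(dimethyl)silyl]oxy}methyl)cyclohexa-1,4-dien-1-yl]but-2-yn-1-one
Product: 9 1-[trans-4,5-dibromo-4-({[tert-butyl(dimethyl)silyl]oxy}methyl)cyclohex-1-en-1-yl]but-2-yn-1-one (racemic)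
Conditions: Br2 (1.0 equiv), CH2Cl2, −78 °C; used without delay
Reagents that add atoms: bromine, BrBr
Why: Electrophilic anti addition of bromine should be chemoselective for C4=C5, the only electron-rich π bond, because C1=C2 and the alkyne are both conjugated to the ketone; both new centres disappear in step 7.

Step 5
Reactants: 9 1-[trans-4,5-dibromo-4-({[tert-butyl(dimethyl)silyl]oxy}methyl)cyclohex-1-en-1-yl]but-2-yn-1-one
Product: 10 (1R)-1-[trans-4,5-dibromo-4-({[tert-butyl(dimethyl)silyl]oxy}methyl)cyclohex-1-en-1-yl]but-2-yn-1-ol (both trans-dibromide diastereomers)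
Conditions: (R)-Me-CBS (20 mol %), catecholborane, CH2Cl2/toluene, −78 °C
Reagents that add atoms: none
Why: Corey–Bakshi–Shibata reduction: the carbonyl should bind boron anti to the bulkier cyclohexenyl group (the slim propynyl acting as the small group), so the (R)-catalyst is expected to give the (1R)-carbinol, which has the spatial arrangement of C1' in the target.

Step 6
Reactants: 10 (1R)-1-[trans-4,5-dibromo-4-({[tert-butyl(dimethyl)silyl]oxy}methyl)cyclohex-1-en-1-yl]but-2-yn-1-ol
Product: 11 (1S)-1-[3,4-dibromo-4-({[tert-butyl(dimethyl)silyl]oxy}methyl)-7-oxabicyclo[4.1.0]heptan-1-yl]but-2-yn-1-ol (core C1–C2 oxirane, bromines on core C4 and C5; ring diastereomers)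
Conditions: VO(acac)2 (5 mol %), t-BuOOH, CH2Cl2, 0 °C
Reagents that add atoms: tert-butyl hydroperoxide, CC(C)(C)OO
Why: Hydroxyl-directed vanadium-catalysed epoxidation acts on the allylic alcohol C1=C2, the only alkene left; the face attacked is immaterial because the oxirane configuration equilibrates in 12.

Step 7
Reactants: 11 (1S)-1-[3,4-dibromo-4-({[tert-butyl(dimethyl)silyl]oxy}methyl)-7-oxabicyclo[4.1.0]heptan-1-yl]but-2-yn-1-ol
Product: 12 (1S)-1-[4-({[tert-butyl(dimethyl)silyl]oxy}methyl)-7-oxabicyclo[4.1.0]hepta-2,4-dien-1-yl]but-2-yn-1-ol (benzene 1,2-oxide; the two oxirane invertomers interconvert through the oxepin, the reactive one is drawn)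
Conditions: DBU (3 equiv), THF, 0 °C → rt; rapid filtration through basic alumina, used at once
Reagents that add atoms: none
Why: Twofold anti E2 dehydrobromination (the classical dibromide route to arene oxides) removes the axial C3–H and C6–H opposite the trans-diaxial bromides; elimination toward the exocyclic CH2OSi is disfavoured because an oxygen-bearing carbon is a poor E2 proton donor, and DBU does not deprotonate the carbinol.

Step 8
Reactants: 12 (1S)-1-[4-({[tert-butyl(dimethyl)silyl]oxy}methyl)-7-oxabicyclo[4.1.0]hepta-2,4-dien-1-yl]but-2-yn-1-ol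
Product: 13 (1S)-1-[3,6-epidioxy-1,2-epoxy-4-({[tert-butyl(dimethyl)silyl]oxy}methyl)cyclohex-4-en-1-yl]but-2-yn-1-ol (core numbering; peroxide bridge anti to the oxirane and on the side of C1'; ring configuration as in the target)
Conditions: O2, tetraphenylporphyrin (1 mol %), base-washed CH2Cl2, green LED, −78 °C; kept cold and taken on directly
Reagents that add atoms: dioxygen, O=O
Why: Proposed new method: photosensitised singlet oxygen should add suprafacially in a concerted [4+2] to the s-cis diene C3=C4–C5=C6 of the benzene-oxide tautomer, forming the C3–O and C6–O bonds; the closest known reaction type is the anti-selective singlet-oxygen cycloaddition to 1-substituted benzene oxides followed by O–O reduction, whereas selection between two interconverting invertomers by an exocyclic carbinol has not been shown. The only ring closed is the temporary 1,2-dioxine bridge (a 2,3-dioxabicyclo[2.2.2]octene, absent from the target), closed by this [4+2] on one face of the diene. C3 and C6 are set cis to each other by the suprafacial addition and anti to the oxirane because the oxirane oxygen screens its own face; C1 and C2, labile until then, are frozen in the configuration of whichever invertomer is trapped. The step therefore needs invertomer selection under Curtin–Hammett conditions, and the free (S)-C1'–OH is meant to supply it: with the small C1'–H turned under the ring (the only group that fits beside the incoming oxygen), only the invertomer with the target ring configuration holds the hydroxyl beside C6 on the attack face, where it can hydrogen-bond the arriving oxygen in a six-membered O–H···O–C6–C1–C1' array, while in the other invertomer that site is taken by the propynyl group and the hydroxyl points toward C2. A non-coordinating solvent and low temperature are chosen to keep this hydrogen bond decisive and to suppress acid-induced aromatisation of 12.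

Step 9
Reactants: 13 (1S)-1-[3,6-epidioxy-1,2-epoxy-4-({[tert-butyl(dimethyl)silyl]oxy}methyl)cyclohex-4-en-1-yl]but-2-yn-1-ol
Product: 14 (1S)-1-[1,2-epoxy-3,6-dihydroxy-4-({[tert-butyl(dimethyl)silyl]oxy}methyl)cyclohex-4-en-1-yl]but-2-yn-1-ol (core numbering; 3-OH and 6-OH cis, both anti to the oxirane)
Conditions: thiourea (2.5 equiv), MeOH, −20 → 0 °C
Reagents that add atoms: none
Why: Thiourea reduces the O–O bond by attack of sulfur on oxygen without breaking any C–O bond, so the cis relationship of the two hydroxyls and their anti relationship to the oxirane are kept, and base-induced Kornblum–DeLaMare cleavage is avoided.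

Step 10
Reactants: 14 (1S)-1-[1,2-epoxy-3,6-dihydroxy-4-({[tert-butyl(dimethyl)silyl]oxy}methyl)cyclohex-4-en-1-yl]but-2-yn-1-ol
Product: 15 (1S,2Z)-1-[1,2-epoxy-3,6-dihydroxy-4-({[tert-butyl(dimethyl)silyl]oxy}methyl)cyclohex-4-en-1-yl]-3-(triethylsilyl)but-2-en-1-ol
Conditions: Et3SiH (1.5 equiv), [Cp*Ru(MeCN)3]PF6 (5 mol %), CH2Cl2, 0 °C → rt
Reagents that add atoms: triethylsilane, CC[SiH](CC)CC
Why: Cationic Cp*Ru-catalysed hydrosilylation adds H and Si trans across the alkyne and, with a free propargylic hydroxyl, places silicon on the distal carbon C3', so Si ends cis to C1' (Z).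

Step 11
Reactants: 15 (1S,2Z)-1-[1,2-epoxy-3,6-dihydroxy-4-({[tert-butyl(dimethyl)silyl]oxy}methyl)cyclohex-4-en-1-yl]-3-(triethylsilyl)but-2-en-1-ol
Product: 16 (1S,2Z)-1-[1,2-epoxy-3,6-dihydroxy-4-({[tert-butyl(dimethyl)silyl]oxy}methyl)cyclohex-4-en-1-yl]-3-iodobut-2-en-1-ol
Conditions: N-iodosuccinimide (1.2 equiv), 2,6-lutidine, (CF3)2CHOH, 0 °C
Reagents that add atoms: N-iodosuccinimide, O=C1CCC(=O)N1I
Why: Electrophilic ipso-iododesilylation in a fluoroalcohol proceeds with retention of alkene geometry because the β-silyl cation loses silicon faster than it rotates, and the vinylsilane is the most nucleophilic π bond present.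

Step 12
Reactants: 17 geranyl acetate
Product: 18 (2E)-5-[(2R)-3,3-dimethyloxiran-2-yl]-3-methylpent-2-en-1-yl acetate
Conditions: D-fructose-derived Shi ketone (30 mol %), potassium peroxymonosulfate, K2CO3, Bu4NHSO4, MeCN/dimethoxymethane/aq. buffer, 0 °C
Reagents that add atoms: potassium peroxymonosulfate, [K+].[O-]S(=O)(=O)OO
Why: Shi epoxidation: the chiral dioxirane attacks the electron-rich 6,7-alkene through a spiro transition state (the 2,3-alkene is deactivated by the allylic acetate) and should set the (R)-oxirane carbon that becomes the secondary carbinol of the terpenoid ring.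

Step 13
Reactants: 18 (2E)-5-[(2R)-3,3-dimethyloxiran-2-yl]-3-methylpent-2-en-1-yl acetate
Product: 19 [(1S,3R)-3-hydroxy-2,2-dimethyl-6-methylidenecyclohexyl]methyl acetate (CH2OAc and OH cis, both equatorial)
Conditions: Cp2TiCl2 (2.2 equiv), Mn dust, THF, rt; then 1 M HCl
Reagents that add atoms: none
Why: Titanocene(III)-mediated radical epoxypolyene cyclisation (homolytic oxirane opening at the tertiary carbon, 6-endo closure through a chair with CH2OAc and O–Ti equatorial, then titanium trapping and β-hydride elimination) gives the exocyclic alkene with the ring CH set cis to the carbinol.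

Step 14
Reactants: 19 [(1S,3R)-3-hydroxy-2,2-dimethyl-6-methylidenecyclohexyl]methyl acetate
Product: 20 [(3R,4S,6R)-6-hydroxy-5,5-dimethyl-1-oxaspiro[2.5]octan-4-yl]methyl acetate (oxirane oxygen equatorial, trans to CH2OAc)
Conditions: mCPBA, CH2Cl2, 0 °C
Reagents that add atoms: 3-chloroperoxybenzoic acid, O=C(OO)c1cccc(Cl)c1
Why: Prilezhaev epoxidation of the exocyclic alkene should occur from the equatorial direction because the axial methyl of the neighbouring gem-dimethyl carbon blocks the axial face, which sets the tertiary C–O bond equatorial.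

Step 15
Reactants: 20 [(3R,4S,6R)-6-hydroxy-5,5-dimethyl-1-oxaspiro[2.5]octan-4-yl]methyl acetate
Product: 21 (1R,2S,4R)-2-(hydroxymethyl)-1,3,3-trimethylcyclohexane-1,4-diol
Conditions: LiAlH4, THF, 0 °C → rt
Reagents that add atoms: none
Why: Hydride opens the spiro-oxirane by SN2 at its unsubstituted CH2, which becomes the axial methyl beside the equatorial tertiary alcohol, and the acetate is reduced off in the same operation.

Step 16
Reactants: 21 (1R,2S,4R)-2-(hydroxymethyl)-1,3,3-trimethylcyclohexane-1,4-diol
Product: 22 (1R,3R,6R)-3,6-dihydroxy-2,2,6-trimethylcyclohexane-1-carbaldehyde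
Conditions: TEMPO (10 mol %), PhI(OAc)2, CH2Cl2, rt
Reagents that add atoms: none
Why: Oxoammonium (TEMPO) oxidation is selective for the primary alcohol over the hindered secondary and the tertiary one and stops at the aldehyde under near-neutral conditions that should not dehydrate the β-hydroxy aldehyde.

Step 17
Reactants: 22 (1R,3R,6R)-3,6-dihydroxy-2,2,6-trimethylcyclohexane-1-carbaldehyde; 23 2-(dichloromethyl)-4,4,5,5-tetramethyl-1,3,2-dioxaborolane
Product: 24 (1R,2R,4R)-1,3,3-trimethyl-2-[(E)-2-(4,4,5,5-tetramethyl-1,3,2-dioxaborolan-2-yl)ethenyl]cyclohexane-1,4-diol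
Conditions: CrCl2 (8 equiv), LiI (4 equiv), THF, rt
Reagents that add atoms: none
Why: Takai-type boryl-olefination: the geminal dichromium reagent formed from the dihalomethylboronate adds to the aldehyde and eliminates to the (E)-alkenylboronate, and the weakly basic chromium species should tolerate the free hydroxyls and the α-stereocentre.

Step 18
Reactants: 16 (1S,2Z)-1-[1,2-epoxy-3,6-dihydroxy-4-({[tert-butyl(dimethyl)silyl]oxy}methyl)cyclohex-4-en-1-yl]-3-iodobut-2-en-1-ol; 24 (1R,2R,4R)-1,3,3-trimethyl-2-[(E)-2-(4,4,5,5-tetramethyl-1,3,2-dioxaborolan-2-yl)ethenyl]cyclohexane-1,4-diol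
Product: 25 tert-butyldimethylsilyl ether of the target (silyl group on the C4 hydroxymethyl oxygen; (2'Z,4'E)-diene)
Conditions: Pd(dppf)Cl2·CH2Cl2 (10 mol %), AsPh3, Cs2CO3, DMF/THF/H2O, rt
Reagents that add atoms: none
Why: Suzuki–Miyaura coupling proceeds with retention at both alkenyl partners and so gives the (2'Z,4'E)-diene, and a carbonate base at room temperature should spare the epoxy triol.

Step 19
Reactants: 25 tert-butyldimethylsilyl ether of the target
Product: 26 target
Conditions: TBAF, AcOH (1:1), THF, 0 °C → rt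
Reagents that add atoms: none
Why: Fluoride-induced desilylation cleaves the primary silyl ether through the strong Si–F bond, and acetic acid buffering keeps the medium from promoting Payne rearrangement of the epoxy alcohols.

**Compound list**

1 | 2-methyl-2-vinyloxirane | CC1(C=C)CO1 | starting material
2 | lithium 2-methylidenebut-3-en-1-olate | [Li+].[O-]CC(=C)C=C | intermediate
3 | tert-butyl(dimethyl)[(2-methylidenebut-3-en-1-yl)oxy]silane | C=CC(=C)CO[Si](C)(C)C(C)(C)C | intermediate
4 | ethyl propiolate | CCOC(=O)C#C | starting material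
5 | ethyl 4-({[tert-butyl(dimethyl)silyl]oxy}methyl)cyclohexa-1,4-diene-1-carboxylate | CCOC(=O)C1=CCC(CO[Si](C)(C)C(C)(C)C)=CC1 | intermediate
6 | prop-1-yn-1-ylmagnesium bromide | CC#C[Mg]Br | starting material
7 | 4-({[tert-butyl(dimethyl)silyl]oxy}methyl)-N-methoxy-N-methylcyclohexa-1,4-diene-1-carboxamide (Weinreb amide) | CON(C)C(=O)C1=CCC(CO[Si](C)(C)C(C)(C)C)=CC1 | intermediate
8 | 1-[4-({[tert-butyl(dimethyl)silyl]oxy}methyl)cyclohexa-1,4-dien-1-yl]but-2-yn-1-one | CC#CC(=O)C1=CCC(CO[Si](C)(C)C(C)(C)C)=CC1 | intermediate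
9 | 1-[trans-4,5-dibromo-4-({[tert-butyl(dimethyl)silyl]oxy}methyl)cyclohex-1-en-1-yl]but-2-yn-1-one (racemic; relative configuration shown) | CC#CC(=O)C1=CC[C@](Br)(CO[Si](C)(C)C(C)(C)C)[C@H](Br)C1 | intermediate
10 | (1R)-1-[trans-4,5-dibromo-4-({[tert-butyl(dimethyl)silyl]oxy}methyl)cyclohex-1-en-1-yl]but-2-yn-1-ol (both dibromide diastereomers) | CC#C[C@H](O)C1=CCC(Br)(CO[Si](C)(C)C(C)(C)C)C(Br)C1 | intermediate
11 | (1S)-1-[3,4-dibromo-4-({[tert-butyl(dimethyl)silyl]oxy}methyl)-7-oxabicyclo[4.1.0]heptan-1-yl]but-2-yn-1-ol (ring diastereomers) | CC#C[C@H](O)C12OC1CC(Br)(CO[Si](C)(C)C(C)(C)C)C(Br)C2 | intermediate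
12 | (1S)-1-[4-({[tert-butyl(dimethyl)silyl]oxy}methyl)-7-oxabicyclo[4.1.0]hepta-2,4-dien-1-yl]but-2-yn-1-ol (reactive invertomer) | CC#C[C@H](O)[C@]12O[C@H]1C=C(CO[Si](C)(C)C(C)(C)C)C=C2 | intermediate
13 | (1S)-1-[3,6-epidioxy-1,2-epoxy-4-({[tert-butyl(dimethyl)silyl]oxy}methyl)cyclohex-4-en-1-yl]but-2-yn-1-ol (peroxide anti to oxirane) | CC#C[C@H](O)[C@]12O[C@H]1[C@@H]3OO[C@H]2C=C3CO[Si](C)(C)C(C)(C)C | intermediate
14 | (1S)-1-[1,2-epoxy-3,6-dihydroxy-4-({[tert-butyl(dimethyl)silyl]oxy}methyl)cyclohex-4-en-1-yl]but-2-yn-1-ol (3,6-diol cis, anti to oxirane) | CC#C[C@H](O)[C@]12O[C@H]1[C@H](O)C(CO[Si](C)(C)C(C)(C)C)=C[C@@H]2O | intermediate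
15 | (1S,2Z)-1-[1,2-epoxy-3,6-dihydroxy-4-({[tert-butyl(dimethyl)silyl]oxy}methyl)cyclohex-4-en-1-yl]-3-(triethylsilyl)but-2-en-1-ol | CC(=C/[C@H](O)[C@]12O[C@H]1[C@H](O)C(CO[Si](C)(C)C(C)(C)C)=C[C@@H]2O)/[Si](CC)(CC)CC | intermediate
16 | (1S,2Z)-1-[1,2-epoxy-3,6-dihydroxy-4-({[tert-butyl(dimethyl)silyl]oxy}methyl)cyclohex-4-en-1-yl]-3-iodobut-2-en-1-ol | CC(=C/[C@H](O)[C@]12O[C@H]1[C@H](O)C(CO[Si](C)(C)C(C)(C)C)=C[C@@H]2O)/I | intermediate
17 | geranyl acetate | CC(C)=CCC/C(C)=C/COC(C)=O | starting material
18 | (2E)-5-[(2R)-3,3-dimethyloxiran-2-yl]-3-methylpent-2-en-1-yl acetate | CC(=O)OC/C=C(\C)CC[C@H]1OC1(C)C | intermediate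
19 | [(1S,3R)-3-hydroxy-2,2-dimethyl-6-methylidenecyclohexyl]methyl acetate | CC(=O)OC[C@@H]1C(C)(C)[C@H](O)CCC1=C | intermediate
20 | [(3R,4S,6R)-6-hydroxy-5,5-dimethyl-1-oxaspiro[2.5]octan-4-yl]methyl acetate | CC(=O)OC[C@@H]1C(C)(C)[C@H](O)CC[C@]12CO2 | intermediate
21 | (1R,2S,4R)-2-(hydroxymethyl)-1,3,3-trimethylcyclohexane-1,4-diol | OC[C@@H]1C(C)(C)[C@H](O)CC[C@@]1(C)O | intermediate
22 | (1R,3R,6R)-3,6-dihydroxy-2,2,6-trimethylcyclohexane-1-carbaldehyde | O=C[C@@H]1C(C)(C)[C@H](O)CC[C@@]1(C)O | intermediate
23 | 2-(dichloromethyl)-4,4,5,5-tetramethyl-1,3,2-dioxaborolane | CC1(C)OB(C(Cl)Cl)OC1(C)C | starting material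
24 | (1R,2R,4R)-1,3,3-trimethyl-2-[(E)-2-(4,4,5,5-tetramethyl-1,3,2-dioxaborolan-2-yl)ethenyl]cyclohexane-1,4-diol | CC1(C)OB(/C=C/[C@@H]2C(C)(C)[C@H](O)CC[C@@]2(C)O)OC1(C)C | intermediate
25 | tert-butyldimethylsilyl ether of the target (on the C4 hydroxymethyl) | CC(=C/[C@H](O)[C@]12O[C@H]1[C@H](O)C(CO[Si](C)(C)C(C)(C)C)=C[C@@H]2O)/C=C/[C@@H]1C(C)(C)[C@H](O)CC[C@@]1(C)O | intermediate
26 | target | CC(=C/[C@H](O)[C@]12O[C@H]1[C@H](O)C(CO)=C[C@@H]2O)/C=C/[C@@H]1C(C)(C)[C@H](O)CC[C@@]1(C)O | target

**Step count**

Total: 19 steps. Longest linear sequence: 13 steps (steps 1–11, 18, 19).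

**Steps most likely to fail**

Step 8. The two oxirane invertomers may be captured with little discrimination, or the mismatched one may react faster; the arene oxide may also aromatise before it is trapped. The fallback removes the need for invertomer selection and sets out from 11. Dess–Martin oxidation of the carbinol gives the epoxy ynone F1. DBU elimination as in step 7 gives the racemic 1-acyl benzene oxide F2, which has no stereocentre outside the ring. Photooxygenation then relies only on the established anti selectivity and gives the racemic anti endoperoxide ketone F3, and thiourea gives the racemic cis-diol ynone F4. Noyori transfer hydrogenation of the ynone with the (R,R)-TsDPEN–Ru(p-cymene) catalyst should set (S)-C1' under catalyst control in both ring enantiomers. This gives 14 together with its ring-enantiomeric diastereomer F5, which is removed by chromatography. The route is rejoined at 14, with at most half of the material.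

Step 5. Hydride delivery may show poor facial selectivity because both carbonyl substituents are π systems, and the dibromo enone may lose HBr toward an arene. The fallback sets out from 9. Luche reduction gives the racemic alcohol F6. Burkholderia cepacia lipase with vinyl acetate should, by the usual size rule for secondary alcohols (cyclohexenyl large, propynyl medium), acetylate the (1S)-enantiomer to the acetate F7 and leave the (1R)-alcohol untouched. The route is rejoined at 10.

Step 11. The iodonium intermediate may be intercepted by a neighbouring hydroxyl or by C4=C5, the oxirane may open in the acidic fluoroalcohol, or the Z geometry may erode. The fallback avoids the iodide and sets out from 14. The same ruthenium-catalysed trans-hydrosilylation with benzyldimethylsilane gives the (Z)-benzyldimethylsilyl alkene F8. Aldehyde 22 is converted by Takai iodo-olefination (CHI3, CrCl2) into the (E)-alkenyl iodide F9. Hiyama–Denmark coupling of the two (Pd2(dba)3, TBAF, THF, rt) forms the diene, and the same fluoride removes the TBS group. The route is rejoined at 26.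

**Further compounds**

F1 | step 8 | 1-[3,4-dibromo-4-({[tert-butyl(dimethyl)silyl]oxy}methyl)-7-oxabicyclo[4.1.0]heptan-1-yl]but-2-yn-1-one (ring diastereomers) | CC#CC(=O)C12OC1CC(Br)(CO[Si](C)(C)C(C)(C)C)C(Br)C2
F2 | step 8 | 1-[4-({[tert-butyl(dimethyl)silyl]oxy}methyl)-7-oxabicyclo[4.1.0]hepta-2,4-dien-1-yl]but-2-yn-1-one (racemic, invertomers equilibrate) | CC#CC(=O)C12OC1C=C(CO[Si](C)(C)C(C)(C)C)C=C2
F3 | step 8 | 1-[3,6-epidioxy-1,2-epoxy-4-({[tert-butyl(dimethyl)silyl]oxy}methyl)cyclohex-4-en-1-yl]but-2-yn-1-one (racemic, peroxide anti to oxirane; relative configuration shown) | CC#CC(=O)[C@]12O[C@H]1[C@@H]3OO[C@H]2C=C3CO[Si](C)(C)C(C)(C)C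
F4 | step 8 | 1-[1,2-epoxy-3,6-dihydroxy-4-({[tert-butyl(dimethyl)silyl]oxy}methyl)cyclohex-4-en-1-yl]but-2-yn-1-one (racemic; relative configuration shown) | CC#CC(=O)[C@]12O[C@H]1[C@H](O)C(CO[Si](C)(C)C(C)(C)C)=C[C@@H]2O
F5 | step 8 | (1S)-carbinol diastereomer of 14 with the enantiomeric ring | CC#C[C@H](O)[C@@]12O[C@@H]1[C@@H](O)C(CO[Si](C)(C)C(C)(C)C)=C[C@H]2O
F6 | step 5 | 1-[trans-4,5-dibromo-4-({[tert-butyl(dimethyl)silyl]oxy}methyl)cyclohex-1-en-1-yl]but-2-yn-1-ol (racemic at the carbinol) | CC#CC(O)C1=CCC(Br)(CO[Si](C)(C)C(C)(C)C)C(Br)C1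
F7 | step 5 | (1S)-1-[trans-4,5-dibromo-4-({[tert-butyl(dimethyl)silyl]oxy}methyl)cyclohex-1-en-1-yl]but-2-yn-1-yl acetate | CC#C[C@@H](OC(C)=O)C1=CCC(Br)(CO[Si](C)(C)C(C)(C)C)C(Br)C1
F8 | step 11 | (1S,2Z)-3-[benzyl(dimethyl)silyl]-1-[1,2-epoxy-3,6-dihydroxy-4-({[tert-butyl(dimethyl)silyl]oxy}methyl)cyclohex-4-en-1-yl]but-2-en-1-ol | CC(=C/[C@H](O)[C@]12O[C@H]1[C@H](O)C(CO[Si](C)(C)C(C)(C)C)=C[C@@H]2O)/[Si](C)(C)Cc1ccccc1
F9 | step 11 | (1R,2R,4R)-2-[(E)-2-iodoethenyl]-1,3,3-trimethylcyclohexane-1,4-diol | I/C=C/[C@@H]1C(C)(C)[C@H](O)CC[C@@]1(C)O
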